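The hydroazulene is disconnected at the ring-fusion bond C3a–C8a and at C7–C8 of the seven-membered ring (azulene locants: C3 isopropyl, C3a carbinol, C6 and C7 diol carbons, C8 methylene, C8a methyl). The feature exploited is that C3a is a carbinol carbon next to quaternary C8a, with oxygenated C7 one methylene further on. One SmI2 operation on an acyclic keto aldehyde enoate makes both bonds: the ketone carbon, umpoled as a ketyl, adds to the enoate β-carbon and closes the cyclopentane; the derived samarium enolate then adds to the aldehyde and closes the cycloheptane. The activating benzyl ester is later lost as CO2.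

Key step: step 8

Remark on the chemistry: bicyclic compounds carry the azulene locants of the target. The two aldol centres made in step 8 (C7 and C8) are left unassigned, because steps 9 and 10 remove both; the SMILES of 14, 15 and 16 therefore carry no descriptor there.

Step 1
Reactants: 1 (4R)-4-benzyl-3-(3-methylbutanoyl)-1,3-oxazolidin-2-one; 2 but-3-en-2-one
Product: 3 (4R)-4-benzyl-3-[(2R)-5-oxo-2-(propan-2-yl)hexanoyl]-1,3-oxazolidin-2-one
Conditions: TiCl4, iPr2NEt, CH2Cl2, 0 °C; then 2, 0 °C
Reagents that add atoms: none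
Why: Michael addition of the chelated chlorotitanium Z-enolate of the N-acyloxazolidinone to the enone should occur on the enolate face opposite the benzyl group of the auxiliary, which sets the isopropyl-bearing centre (future C3) as R.

Step 2
Reactants: 3 (4R)-4-benzyl-3-[(2R)-5-oxo-2-(propan-2-yl)hexanoyl]-1,3-oxazolidin-2-one
Product: 4 benzyl (2E,6R)-6-[(4R)-4-benzyl-2-oxo-1,3-oxazolidine-3-carbonyl]-3,7-dimethyloct-2-enoate
Conditions: (EtO)2P(O)CH2CO2Bn, NaH, THF, 0 °C to rt; E isomer separated by chromatography
Reagents that add atoms: benzyl 2-(diethoxyphosphoryl)acetate CCOP(=O)(CC(=O)OCc1ccccc1)OCC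
Why: Horner–Wadsworth–Emmons olefination of the unhindered methyl ketone should favour the E-enoate, while the stabilised phosphonate anion spares the imide and does not enolise its hindered α-centre; no stereocentre is formed.

Step 3
Reactants: 4 benzyl (2E,6R)-6-[(4R)-4-benzyl-2-oxo-1,3-oxazolidine-3-carbonyl]-3,7-dimethyloct-2-enoate
Product: 5 benzyl (2E,6R)-6-[(ethylsulfanyl)carbonyl]-3,7-dimethyloct-2-enoate
Conditions: EtSH, n-BuLi, THF, 0 °C
Reagents that add atoms: ethanethiol CCS
Why: Acyl transfer from the N-acyloxazolidinone to lithium ethanethiolate (thiolysis of the auxiliary) should take place at the exocyclic carbonyl only and without epimerisation, since the thiolate is a weak base; the hindered benzyl enoate is left alone at 0 °C.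

Step 4
Reactants: 6 2-methyl-2-vinyloxirane (racemic); 7 benzyl alcohol
Product: 8 (2R)-2-(benzyloxy)-2-methylbut-3-en-1-ol
Conditions: Pd2(dba)3·CHCl3 (1 mol%), (1S,2S)-N,N'-bis[2-(diphenylphosphino)benzoyl]cyclohexane-1,2-diamine (3 mol%), Et3B (1 mol%), CH2Cl2, rt
Reagents that add atoms: none
Why: Palladium-catalysed dynamic kinetic asymmetric allylic etherification: the racemic vinyl epoxide ionises to rapidly interconverting π-allylpalladium alkoxides, the borate formed with Et3B delivers benzyl alcohol to the more substituted allyl terminus, and the chiral diphosphine (the enantiomer chosen being the one that leads to the R ether) sets the quaternary centre (future C6).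

Step 5
Reactants: 8 (2R)-2-(benzyloxy)-2-methylbut-3-en-1-ol
Product: 9 {[(2R)-2-(benzyloxy)-2-methylbut-3-en-1-yl]oxy}triethylsilane
Conditions: Et3SiCl, imidazole, CH2Cl2, 0 °C
Reagents that add atoms: chlorotriethylsilane CC[Si](Cl)(CC)CC
Why: Silylation of the primary alcohol with a silyl chloride and imidazole is routine and masks the hydroxyl for the hydroboration; no stereocentre is touched.

Step 6
Reactants: 9 {[(2R)-2-(benzyloxy)-2-methylbut-3-en-1-yl]oxy}triethylsilane; 5 benzyl (2E,6R)-6-[(ethylsulfanyl)carbonyl]-3,7-dimethyloct-2-enoate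
Product: 11 benzyl (2E,6R,10R)-10-(benzyloxy)-3,10-dimethyl-7-oxo-6-(propan-2-yl)-11-[(triethylsilyl)oxy]undec-2-enoate, via alkylborane 10 (not isolated)
Conditions: 9-BBN, THF, 0 °C to rt; then 5, Pd(PPh3)4 (5 mol%), CuTC (copper thiophene-2-carboxylate, CuO2CC4H3S, 1.5 equiv), Cs2CO3 (promoter), THF, 45 °C
Reagents that add atoms: none
Why: Anti-Markovnikov hydroboration of the terminal alkene with 9-BBN followed by a Liebeskind–Srogl thioester–organoboron cross-coupling should give the ketone under conditions mild enough to leave the enoate untouched and the α-stereocentre of the acyl partner unepimerised; no stereocentre is formed.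

Step 7
Reactants: 11 benzyl (2E,6R,10R)-10-(benzyloxy)-3,10-dimethyl-7-oxo-6-(propan-2-yl)-11-[(triethylsilyl)oxy]undec-2-enoate
Product: 12 benzyl (2E,6R,10R)-10-(benzyloxy)-3,10-dimethyl-7,11-dioxo-6-(propan-2-yl)undec-2-enoate
Conditions: (COCl)2, DMSO, CH2Cl2, −78 to −30 °C; then Et3N
Reagents that add atoms: none
Why: Swern conditions should oxidise the primary triethylsilyl ether directly to the aldehyde (oxidative desilylation through the alkoxysulfonium salt), the tertiary benzyl ether and the ketone being inert and the new aldehyde having no α-hydrogen.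

Step 8
Reactants: 12 benzyl (2E,6R,10R)-10-(benzyloxy)-3,10-dimethyl-7,11-dioxo-6-(propan-2-yl)undec-2-enoate
Product: 14 benzyl (3R,3aS,6R,8aR)-6-(benzyloxy)-3a,7-dihydroxy-6,8a-dimethyl-3-(propan-2-yl)decahydroazulene-8-carboxylate, via samarium enolate 13 (not isolated)
Conditions: SmI2 (3 equiv), THF–t-BuOH (4:1), −78 to 0 °C
Reagents that add atoms: none
Why: Electron transfer from SmI2 to the ketone gives a ketyl radical anion whose carbon (future C3a) adds to the enoate β-carbon (future C8a), and a second electron turns the resulting α-ester radical into a trivalent samarium enolate (13) whose α-carbon (future C8) adds to the aldehyde (future C7). The closest known reaction type is the SmI2 radical cyclisation–aldol cascade of dicarbonyl compounds that carry an α,β-unsaturated ester. The cyclopentane closes by 5-exo-trig radical addition and the cycloheptane by an intramolecular aldol addition of the exocyclic ester enolate (7-(enolexo)-exo-trig). C3a and C8a are set by the existing C3 centre through a chair-like 5-exo transition state with the isopropyl group pseudo-equatorial and the samarium-bound ketyl oxygen anti to the enoate, which should place hydroxyl, methyl and isopropyl on one face of the cyclopentane and the two chains that close the seven-membered ring cis on the other; C6 is carried in from 8 and the C7 and C8 centres need no control. The step needs the ketone, not the aldehyde, to start the sequence: electron transfer is reversible, the ketone ketyl has a fast irreversible 5-exo exit to the enoate five atoms away, whereas the neopentylic aldehyde has no acceptor in reach except the hindered ketone. The trans relation of the tertiary samarium alkoxide and the ester arm also prevents lactonisation, and t-BuOH is too hindered to protonate the enolate before the aldol step.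

Step 9
Reactants: 14 benzyl (3R,3aS,6R,8aR)-6-(benzyloxy)-3a,7-dihydroxy-6,8a-dimethyl-3-(propan-2-yl)decahydroazulene-8-carboxylate
Product: 15 benzyl (3R,3aS,6R,8aR)-6-(benzyloxy)-3a-hydroxy-6,8a-dimethyl-7-oxo-3-(propan-2-yl)decahydroazulene-8-carboxylate
Conditions: Dess–Martin periodinane, CH2Cl2, rt
Reagents that add atoms: none
Why: Dess–Martin oxidation of the only secondary alcohol should give the β-keto ester and thereby removes the uncontrolled carbinol centre, the tertiary alcohol being inert.

Step 10
Reactants: 15 benzyl (3R,3aS,6R,8aR)-6-(benzyloxy)-3a-hydroxy-6,8a-dimethyl-7-oxo-3-(propan-2-yl)decahydroazulene-8-carboxylate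
Product: 17 (3R,3aS,6R,8aR)-3a,6-dihydroxy-6,8a-dimethyl-3-(propan-2-yl)decahydroazulen-7-one, via keto acid 16 (not isolated)
Conditions: H2 (1 atm), Pd(OH)2/C, EtOAc, rt; then 50 °C
Reagents that add atoms: none
Why: Hydrogenolysis cleaves the benzyl ester and the tertiary benzyl ether, and the resulting β-keto acid should lose CO2 on gentle warming (decarboxylation through the six-membered enol transition state), which removes the activating group and the second uncontrolled centre.

Step 11
Reactants: 17 (3R,3aS,6R,8aR)-3a,6-dihydroxy-6,8a-dimethyl-3-(propan-2-yl)decahydroazulen-7-one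
Product: 18 (3R,3aS,6R,7R,8aR)-6,8a-dimethyl-3-(propan-2-yl)decahydroazulene-3a,6,7-triol
Conditions: Me4NBH(OAc)3, MeCN–AcOH (1:1), −20 °C to rt
Reagents that add atoms: none
Why: Hydroxyl-directed triacetoxyborohydride reduction: the C6 tertiary hydroxyl exchanges an acetate on boron and delivers hydride intramolecularly to the neighbouring carbonyl from its own face, so the new C7 hydroxyl should come out trans to the C6 hydroxyl (7R).

Step 12
Reactants: 18 (3R,3aS,6R,7R,8aR)-6,8a-dimethyl-3-(propan-2-yl)decahydroazulene-3a,6,7-triol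
Product: 19 (3R,3aS,6R,7R,8aR)-3a,6-dihydroxy-6,8a-dimethyl-3-(propan-2-yl)decahydroazulen-7-yl 4-methoxybenzoate
Conditions: 4-MeOC6H4COCl, DMAP (cat.), pyridine, CH2Cl2, 0 °C to rt
Reagents that add atoms: 4-methoxybenzoyl chloride COc1ccc(cc1)C(Cl)=O
Why: Acylation of the secondary hydroxyl with the acid chloride under nucleophilic catalysis by DMAP; the two tertiary hydroxyls are too hindered to react, and no stereocentre is touched.

Compound list

1 | (4R)-4-benzyl-3-(3-methylbutanoyl)-1,3-oxazolidin-2-one | CC(C)CC(=O)N1[C@H](Cc2ccccc2)COC1=O | starting material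
2 | but-3-en-2-one | CC(=O)C=C | starting material
3 | (4R)-4-benzyl-3-[(2R)-5-oxo-2-(propan-2-yl)hexanoyl]-1,3-oxazolidin-2-one | CC(=O)CC[C@H](C(C)C)C(=O)N1[C@H](Cc2ccccc2)COC1=O | intermediate
4 | benzyl (2E,6R)-6-[(4R)-4-benzyl-2-oxo-1,3-oxazolidine-3-carbonyl]-3,7-dimethyloct-2-enoate | O=C(OCc1ccccc1)/C=C(\C)CC[C@H](C(C)C)C(=O)N1[C@H](Cc2ccccc2)COC1=O | intermediate
5 | benzyl (2E,6R)-6-[(ethylsulfanyl)carbonyl]-3,7-dimethyloct-2-enoate | O=C(OCc1ccccc1)/C=C(\C)CC[C@H](C(C)C)C(=O)SCC | intermediate
6 | 2-methyl-2-vinyloxirane (racemic) | CC1(CO1)C=C | starting material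
7 | benzyl alcohol | OCc1ccccc1 | starting material
8 | (2R)-2-(benzyloxy)-2-methylbut-3-en-1-ol | C=C[C@@](C)(OCc1ccccc1)CO | intermediate
9 | {[(2R)-2-(benzyloxy)-2-methylbut-3-en-1-yl]oxy}triethylsilane | C=C[C@@](C)(OCc1ccccc1)CO[Si](CC)(CC)CC | intermediate
10 | 9-{(3R)-3-(benzyloxy)-3-methyl-4-[(triethylsilyl)oxy]butyl}-9-borabicyclo[3.3.1]nonane | C(C[C@@](C)(OCc1ccccc1)CO[Si](CC)(CC)CC)B1C2CCCC1CCC2 | intermediate (not isolated)
11 | benzyl (2E,6R,10R)-10-(benzyloxy)-3,10-dimethyl-7-oxo-6-(propan-2-yl)-11-[(triethylsilyl)oxy]undec-2-enoate | O=C(OCc1ccccc1)/C=C(\C)CC[C@H](C(C)C)C(=O)CC[C@@](C)(OCc1ccccc1)CO[Si](CC)(CC)CC | intermediate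
12 | benzyl (2E,6R,10R)-10-(benzyloxy)-3,10-dimethyl-7,11-dioxo-6-(propan-2-yl)undec-2-enoate | O=C(OCc1ccccc1)/C=C(\C)CC[C@H](C(C)C)C(=O)CC[C@@](C)(OCc1ccccc1)C=O | intermediate
13 | samarium enolate: cyclopentane from the first ring closure, as bis(diiodosamarium) tertiary alkoxide and benzyl ester enolate, aldehyde still free | O=C[C@](C)(OCc1ccccc1)CC[C@]2(O[Sm](I)I)[C@@H](C(C)C)CC[C@]2(C)C=C(O[Sm](I)I)OCc1ccccc1 | intermediate (not isolated)
14 | benzyl (3R,3aS,6R,8aR)-6-(benzyloxy)-3a,7-dihydroxy-6,8a-dimethyl-3-(propan-2-yl)decahydroazulene-8-carboxylate (C7 and C8 unassigned) | OC2C(C(=O)OCc1ccccc1)[C@@]3(C)CC[C@H](C(C)C)[C@@]3(O)CC[C@@]2(C)OCc1ccccc1 | intermediate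
15 | benzyl (3R,3aS,6R,8aR)-6-(benzyloxy)-3a-hydroxy-6,8a-dimethyl-7-oxo-3-(propan-2-yl)decahydroazulene-8-carboxylate (C8 unassigned) | O=C2C(C(=O)OCc1ccccc1)[C@@]3(C)CC[C@H](C(C)C)[C@@]3(O)CC[C@@]2(C)OCc1ccccc1 | intermediate
16 | (3R,3aS,6R,8aR)-3a,6-dihydroxy-6,8a-dimethyl-7-oxo-3-(propan-2-yl)decahydroazulene-8-carboxylic acid (C8 unassigned) | O=C2C(C(=O)O)[C@@]3(C)CC[C@H](C(C)C)[C@@]3(O)CC[C@@]2(C)O | intermediate (not isolated)
17 | (3R,3aS,6R,8aR)-3a,6-dihydroxy-6,8a-dimethyl-3-(propan-2-yl)decahydroazulen-7-one | O=C2C[C@@]3(C)CC[C@H](C(C)C)[C@@]3(O)CC[C@@]2(C)O | intermediate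
18 | (3R,3aS,6R,7R,8aR)-6,8a-dimethyl-3-(propan-2-yl)decahydroazulene-3a,6,7-triol | O[C@@H]2C[C@@]3(C)CC[C@H](C(C)C)[C@@]3(O)CC[C@@]2(C)O | intermediate
19 | (3R,3aS,6R,7R,8aR)-3a,6-dihydroxy-6,8a-dimethyl-3-(propan-2-yl)decahydroazulen-7-yl 4-methoxybenzoate | COc1ccc(C(=O)O[C@@H]2C[C@@]3(C)CC[C@H](C(C)C)[C@@]3(O)CC[C@@]2(C)O)cc1 | target

Total step count: 12. Longest linear sequence: 10 steps (steps 1, 2, 3, 6, 7, 8, 9, 10, 11, 12).

Steps most likely to fail

Step 8. The aldehyde may be reduced in competition with the ketone (pinacol-type coupling of the two carbonyl groups), the samarium enolate may be protonated before the aldol ring closure, or the facial selectivity of the 5-exo addition may be poor. The fallback separates the two bond formations and sets out from 11, where the aldehyde is still masked. SmI2 in THF–MeOH at −78 °C should effect the ketyl–olefin cyclisation alone and give the cyclopentanol ester benzyl 2-[(1R,2S,3R)-2-{(3R)-3-(benzyloxy)-3-methyl-4-[(triethylsilyl)oxy]butyl}-2-hydroxy-1-methyl-3-(propan-2-yl)cyclopentyl]acetate F1. Swern oxidative desilylation as in step 7 should then give the aldehyde benzyl 2-[(1R,2S,3R)-2-[(3R)-3-(benzyloxy)-3-methyl-4-oxobutyl]-2-hydroxy-1-methyl-3-(propan-2-yl)cyclopentyl]acetate F2, which may rest as its six-membered lactol. LiN(SiMe3)2 (2.2 equiv) in THF at −78 °C forms the ester enolate, which has only the non-enolisable aldehyde to attack, and the intramolecular aldol addition comes back to the route at 14.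

Step 6. Transfer of the alkyl group from boron to the hindered, α-branched acylpalladium species may be slow, so that protodeboronation and loss of the thioester take over. The fallback sets out from alkylborane 10 (made from 9 as in step 6) and replaces boron by zinc. Oxidation with NaBO3·4H2O gives the alcohol (3R)-3-(benzyloxy)-3-methyl-4-[(triethylsilyl)oxy]butan-1-ol F3. An Appel reaction (I2, PPh3, imidazole) gives the iodide {[(2R)-2-(benzyloxy)-4-iodo-2-methylbutyl]oxy}triethylsilane F4. Zinc dust with LiCl in THF gives the alkylzinc iodide [(3R)-3-(benzyloxy)-3-methyl-4-(triethylsilyloxy)butyl]zinc iodide F5, used in solution. A Fukuyama coupling of this reagent with 5 (PdCl2(PPh3)2, toluene–THF, rt) comes back to the route at 11.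

Step 11. Facial selectivity may be poor if the ring-fusion hydroxyl competes as the directing group or if delivery through the five-membered arrangement is slow, which would give the cis diol. The fallback sets out from 17 and replaces substrate direction by reagent control. A Corey–Bakshi–Shibata reduction with (S)-2-methyl-CBS-oxazaborolidine and BH3·SMe2 (excess, to take up the two hydroxyls) distinguishes the quaternary C6 side from the C8 methylene and should give the 7R alcohol. It comes back to the route at 18 and makes no new compound (F0).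

Further compounds

F1 | step 8 | benzyl 2-[(1R,2S,3R)-2-{(3R)-3-(benzyloxy)-3-methyl-4-[(triethylsilyl)oxy]butyl}-2-hydroxy-1-methyl-3-(propan-2-yl)cyclopentyl]acetate | CC[Si](CC)(CC)OC[C@](C)(OCc1ccccc1)CC[C@]2(O)[C@@H](C(C)C)CC[C@]2(C)CC(=O)OCc1ccccc1
F2 | step 8 | benzyl 2-[(1R,2S,3R)-2-[(3R)-3-(benzyloxy)-3-methyl-4-oxobutyl]-2-hydroxy-1-methyl-3-(propan-2-yl)cyclopentyl]acetate | O=C[C@](C)(OCc1ccccc1)CC[C@]2(O)[C@@H](C(C)C)CC[C@]2(C)CC(=O)OCc1ccccc1
F3 | step 6 | (3R)-3-(benzyloxy)-3-methyl-4-[(triethylsilyl)oxy]butan-1-ol | OCC[C@@](C)(OCc1ccccc1)CO[Si](CC)(CC)CC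
F4 | step 6 | {[(2R)-2-(benzyloxy)-4-iodo-2-methylbutyl]oxy}triethylsilane | ICC[C@@](C)(OCc1ccccc1)CO[Si](CC)(CC)CC
F5 | step 6 | [(3R)-3-(benzyloxy)-3-methyl-4-(triethylsilyloxy)butyl]zinc iodide | I[Zn]CC[C@@](C)(OCc1ccccc1)CO[Si](CC)(CC)CC
F0 | step 11 | none | none
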